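## Retrosynthetic overview
1. C2–C3: the acetic acid unit is added last, as a bis-silyl ketene acetal, to the C3 peroxycarbenium ion of 17. Axial attack sets C3.
2. C6–C7: E-vinylsilane 16 adds to the C6 peroxycarbenium ion from bis-ketal 7. Axial attack sets C6 and joins the two halves.
3. The only ring, the 1,2-dioxane, is made first. Light-driven O2 incorporation (decatungstate C–H hydroperoxidation of lactol ether 6) is followed by O→O–O ring expansion to 7.
4. C4 is bought with (S)-epichlorohydrin (malonate cyclopropane-lactone, MeCu opening, Krapcho, EtLi).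
5. C10 comes from (R)-1,2-epoxybutane by 1,3-chirality transfer in a ketal-Claisen rearrangement. The 7E alkene comes from syn-ethylcupration of alkyne 14.

Assumption: carbons that are ionised later (C2 of 6, C3 and C6 of 7, C3 of 17) are carried as epimer mixtures and written without descriptors. Both chiral epoxides are taken as inexpensive commercial materials.

## Route

Step 1
Reactants: 1 (S)-epichlorohydrin; 2 diethyl malonate
Product: 3 ethyl (1R,5S)-2-oxo-3-oxabicyclo[3.1.0]hexane-1-carboxylate
Conditions: NaOEt (1.1 equiv), EtOH, 0 °C → reflux
Reagents that add atoms: none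
Why: Alkylation/lactonisation cascade in which malonate opens the epoxide at CH2, the alkoxide re-closes onto CH2Cl, and a 3-exo-tet enolate attack (inversion) followed by lactonisation gives the cis-fused cyclopropane lactone, so the bought stereocentre is relayed cleanly.

Step 2
Reactants: 3
Product: 4 ethyl (4S)-4-ethyl-2-oxooxolane-3-carboxylate (C3 epimers)
Conditions: MeMgBr (1.3 equiv), CuI (0.2 equiv), THF, −30 °C
Reagents that add atoms: methylmagnesium bromide, C[Mg]Br
Why: Cu-catalysed homoconjugate addition opens the doubly activated cyclopropane at its CH2 and turns it into the ethyl branch without touching the stereocentre (future C4).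

Step 3
Reactants: 4
Product: 5 (4S)-4-ethyloxolan-2-one
Conditions: LiCl, H2O, DMSO, 145 °C
Reagents that add atoms: none
Why: Krapcho dealkoxycarbonylation removes the ester and leaves C4, which is not acidic, untouched.

Step 4
Reactants: 5
Product: 6 (4S)-2,4-diethyl-2-methoxyoxolane (C2 epimers)
Conditions: EtLi (1.05 equiv), Et2O, −78 °C; then MeOH, HC(OMe)3, CSA (cat.), −78 °C → rt
Reagents that add atoms: ethyllithium, [Li]CC; methanol, CO
Why: Organolithium mono-addition to a γ-lactone stops at the lithium lactolate at −78 °C, and acid-catalysed ketalisation then locks the cyclic form.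

Step 5 (key step)
Reactants: 6
Product: 7 (4S)-4,6-diethyl-3,6-dimethoxy-1,2-dioxane (C3/C6 epimers)
Conditions: O2 (1 atm), (n-Bu4N)4W10O32 (2 mol %), MeCN, 390 nm LEDs, 0 °C, to about 80 % conversion; then MeOH (5 equiv), HC(OMe)3, CSA (5 mol %), CH2Cl2, 0 °C
Reagents that add atoms: dioxygen, O=O; methanol, CO
Why: Proposed new method: excited decatungstate abstracts the only ring α-oxy C–H (oxolane C5–H, the future C3), the radical traps triplet O2 and back-HAT gives the 5-hydroperoxy lactol ether, whose OOH then captures the C2 oxocarbenium ion released from the ketal by acid (transannular peroxyketalisation to a 2,3,7-trioxabicyclo[2.2.1]heptane), and methanolysis of the strained O-bridge gives the 1,2-dioxane bis-ketal with C4 as a spectator; the closest known chemistry is photosensitised or decatungstate autoxidation of tetrahydrofuran to 2-hydroperoxytetrahydrofuran, combined with acid-catalysed peroxyketalisation of 1,4-dicarbonyls.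

Step 6
Reactants: 8 (R)-1,2-epoxybutane
Product: 9 (3R)-pent-1-en-3-ol
Conditions: Me3S+I− (3 equiv), n-BuLi (2.9 equiv), THF, −10 °C → rt
Reagents that add atoms: trimethylsulfonium iodide, C[S+](C)C.[I-]
Why: Sulfonium-ylide one-carbon homologation of a terminal epoxide to an allylic alcohol (ring opening at CH2, then ylide-mediated elimination) never breaks the C–O stereocentre.

Step 7
Reactants: 9; 10 (Z)-hex-3-ene (4 equiv)
Product: 11 (3R,4E)-hept-4-en-3-ol
Conditions: Hoveyda–Grubbs II (2 mol %), CH2Cl2, 40 °C; AgNO3–SiO2 chromatography to E:Z > 30:1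
Reagents that add atoms: none
Why: Olefin cross-metathesis with an achiral Ru catalyst gives the thermodynamic E allylic alcohol with the carbinol untouched, and geometric purity matters because any Z isomer would deliver the opposite C10 configuration in step 8.

Step 8
Reactants: 11; 12 2-methoxypropene (5 equiv)
Product: 13 (4R,5E)-4-ethyloct-5-en-2-one
Conditions: PPTS (3 mol %), xylene, sealed tube, 135 °C
Reagents that add atoms: none
Why: Ketal-Claisen (Saucy–Marbet) rearrangement through a chair transition state with the carbinol ethyl group equatorial forms the new C–C bond on the face the C–O bond leaves, so (3R,4E) gives (R) at the new centre (C10) and an E alkene.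

Step 9
Reactants: 13
Product: 14 (4R,5E)-4-ethyloct-5-en-1-yne
Conditions: LDA, THF, −78 °C; ClP(O)(OEt)2; LDA (2.3 equiv), −78 °C → rt
Reagents that add atoms: none
Why: Kinetic methyl-side enol phosphate formation followed by base elimination converts the methyl ketone to the terminal alkyne, and C10 is not acidic enough to be affected.

Step 10
Reactants: 14
Product: 15 (1E,4R,5E)-2,4-diethyl-1-iodoocta-1,5-diene
Conditions: EtMgBr, CuBr·SMe2, Et2O–Me2S, −45 → −25 °C; then I2, THF, −50 → 0 °C
Reagents that add atoms: ethylmagnesium bromide, CC[Mg]Br; iodine, II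
Why: Normant carbocupration adds Et–Cu syn with Et on the internal carbon, and iodinolysis with retention fixes the trisubstituted geometry (I cis to Et, which is E).

Step 11
Reactants: 15
Product: 16 [(1E,4R,5E)-2,4-diethylocta-1,5-dien-1-yl]trimethylsilane
Conditions: t-BuLi (2.1 equiv), Et2O, −78 °C; TMSCl
Reagents that add atoms: chlorotrimethylsilane, C[Si](C)(C)Cl
Why: Stereoretentive iodine–lithium exchange and silylation give a non-reducing alkenyl nucleophile that is compatible with the O–O bond.

Step 12
Reactants: 7 (1.2 equiv); 16
Product: 17 (4S,6R)-6-[(1E,4R,5E)-2,4-diethylocta-1,5-dien-1-yl]-4,6-diethyl-3-methoxy-1,2-dioxane (C3 epimers)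
Conditions: TMSOTf (0.3 equiv), 2,6-di-tert-butyl-4-methylpyridine (0.1 equiv), CH2Cl2, −78 → −50 °C
Reagents that add atoms: none
Why: Proposed new method: silyl triflate removes the more labile ketal methoxy group to give the tertiary peroxycarbenium ion (peroxide loss only re-closes, MeOTMS loss is irreversible), the half-chair with C4-Et pseudo-equatorial and 3-OMe anomerically axial is attacked along the axial trajectory anti to C4-Et by the Si-bearing carbon of 16, and the tertiary β-silyl cation collapses with retention of alkene geometry while releasing TMS+ as chain carrier, giving (6R) with the alkenyl group axial; the closest known reactions are Hosomi–Sakurai and Mukaiyama trapping of peroxycarbenium ions by allylsilanes and silyl enol ethers, and ipso-substitution of vinylsilanes by oxocarbenium ions.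

Step 13
Reactants: 17; 18 1,1-bis(trimethylsilyloxy)ethene (2.5 equiv)
Product: 19 plakortide N
Conditions: TMSOTf (0.5 equiv), CH2Cl2, −78 → −45 °C; pH 4 citrate work-up
Reagents that add atoms: none
Why: Mukaiyama-type addition of a silyl ketene acetal to a cyclic peroxycarbenium ion (known for 3-alkoxy-1,2-dioxolanes and -dioxanes), in which the quaternary C6 locks the conformer with C4-Et and C6-Et equatorial, so axial attack on the face opposite the axial alkenyl group places CH2CO2H cis to C4-Et (3S), and work-up frees the acid from its silyl ester.

## Compound list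
1 | (S)-epichlorohydrin | ClC[C@@H]1CO1 | starting material
2 | diethyl malonate | CCOC(=O)CC(=O)OCC | starting material
3 | ethyl (1R,5S)-2-oxo-3-oxabicyclo[3.1.0]hexane-1-carboxylate | O=C1OC[C@H]2C[C@@]12C(=O)OCC | intermediate
4 | ethyl (4S)-4-ethyl-2-oxooxolane-3-carboxylate | CCOC(=O)C1C(=O)OC[C@H]1CC | intermediate
5 | (4S)-4-ethyloxolan-2-one | CC[C@@H]1COC(=O)C1 | intermediate
6 | (4S)-2,4-diethyl-2-methoxyoxolane | CC[C@@H]1COC(CC)(OC)C1 | intermediate
7 | (4S)-4,6-diethyl-3,6-dimethoxy-1,2-dioxane | CCC1(OC)C[C@H](CC)C(OC)OO1 | intermediate
8 | (R)-1,2-epoxybutane | CC[C@@H]1CO1 | starting material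
9 | (3R)-pent-1-en-3-ol | CC[C@@H](O)C=C | intermediate
10 | (Z)-hex-3-ene | CC/C=C\CC | starting material
11 | (3R,4E)-hept-4-en-3-ol | CC[C@@H](O)/C=C/CC | intermediate
12 | 2-methoxypropene | COC(C)=C | starting material
13 | (4R,5E)-4-ethyloct-5-en-2-one | CC/C=C/[C@H](CC)CC(C)=O | intermediate
14 | (4R,5E)-4-ethyloct-5-en-1-yne | CC/C=C/[C@H](CC)CC#C | intermediate
15 | (1E,4R,5E)-2,4-diethyl-1-iodoocta-1,5-diene | CC/C=C/[C@H](CC)C/C(=C/I)CC | intermediate
16 | [(1E,4R,5E)-2,4-diethylocta-1,5-dien-1-yl]trimethylsilane | CC/C=C/[C@H](CC)C/C(=C/[Si](C)(C)C)CC | intermediate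
17 | (4S,6R)-6-[(1E,4R,5E)-2,4-diethylocta-1,5-dien-1-yl]-4,6-diethyl-3-methoxy-1,2-dioxane | CC/C=C/[C@H](CC)C/C(=C/[C@@]1(CC)C[C@H](CC)C(OC)OO1)CC | intermediate
18 | 1,1-bis(trimethylsilyloxy)ethene | C=C(O[Si](C)(C)C)O[Si](C)(C)C | starting material
19 | plakortide N, 2-[(3S,4S,6R)-6-[(1E,4R,5E)-2,4-diethylocta-1,5-dien-1-yl]-4,6-diethyl-1,2-dioxan-3-yl]acetic acid | CC/C=C/[C@H](CC)C/C(=C/[C@@]1(CC)C[C@H](CC)[C@H](CC(=O)O)OO1)CC | target

## Step count and risks
Total steps: 13. Longest linear sequence: 8 (steps 6–13). The other branch is 7 steps (1–5, 12, 13).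

The three steps most likely to fail:

1. **Step 5 (new, photochemical).**
   - Risks: a second HAT on the hydroperoxy acetal could over-oxidise it to the lactone. Methanol exchange could expel H2O2.
   - Fallback (known chemistry): take the step-4 lactol as open (S)-5-(hydroxymethyl)heptan-3-one and oxidise it under Swern conditions to (S)-2-ethyl-4-oxohexanal. Condense that with H2O2·urea in MeOH with acid, a peroxyketalisation of a 1,4-dicarbonyl, to reach 7.

2. **Step 12 (new).**
   - Risks: the bond joins a tertiary cation to a hindered trisubstituted vinylsilane, so proton loss, protodesilylation or ring-opened ether products could compete.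
   - Fallback (known chemistry): lithiate 15 and add it to the ketone of (S)-2-ethyl-4-oxohexanal dimethyl acetal. Treat the tertiary allylic alcohol–acetal with anhydrous H2O2 and catalytic acid, so the hydroperoxy acetal captures the allyl cation. This gives 17 plus its 6-epimer, which are separated by chromatography.

3. **Step 13.**
   - Risks: TMSOTf may ionise the tertiary allylic C6–O bond. E1 loss of C4–H from the C3 cation would erode C4. The 3,4-cis selectivity may be lower than predicted.
   - Fallback: hydrolyse 17 to the peroxy-hemiacetal and trap the ring-opened hydroperoxy aldehyde with Ph3P=CHCO2Me. Close the ring by amine-catalysed intramolecular oxa-Michael addition, which probably favours the undesired 3,4-trans isomer, separate the 3,4-cis isomer, and cleave the ester with LiOH.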